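The piperidine ring is cut across N1–C2 and C4–C5: N1, C6 and C5 come from a 2-alkyl-N-tosylaziridine that already carries the whole dihydroxyhexadecyl chain, and C4, C3, C2 and the C2 methyl from a ketal-masked butanone homoenolate. In one flask, copper-catalysed Grignard opening of the aziridine (C4–C5) and acid-driven cyclodehydration (N1–C2) give a cyclic ene-sulfonamide. The step exploits the 1,5-relation of N1 and C2 in the ring and the fact that the C2 methyl, C3 hydroxyl and C6 chain are all equatorial, so C6 alone steers C2 and C3 in one later hydroboration. The chain centre C4' and C6 both stem from one C2-symmetric diepoxide.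

Key step: step 9

Remark (assumption): ring atoms are N1, C2 (methyl), C3 (OH), C4, C5, C6 and the side chain is C1'–C16' counted from C6; the cobalt salen enantiomer called (R,R) is taken as the one that leaves (R)-configured monoalkyl oxiranes unhydrolysed.

Step 1
Reactants: 1 1-bromo-8-chlorooctane; 2 (S)-propylene oxide
Product: 4 (2S)-11-chloroundecan-2-ol, via 8-chlorooctylmagnesium bromide 3 (not isolated)
Conditions: Mg, THF, 25 °C; then CuI (10 mol %), 2, −30 to 0 °C; aq NH4Cl
Reagents that add atoms: none
Why: Magnesium inserts into the C–Br bond in preference to C–Cl and the copper-catalysed Grignard opens the oxirane by SN2 attack at its CH2 terminus (Grignard epoxide opening), so the (S) centre of 2 is carried into 4 untouched.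

Step 2
Reactants: 4 (2S)-11-chloroundecan-2-ol
Product: 5 ({[(2S)-11-chloroundecan-2-yl]oxy}methyl)benzene
Conditions: NaH, BnBr, DMF, 0 °C to rt
Reagents that add atoms: benzyl bromide, BrCc1ccccc1
Why: Williamson ether synthesis of the sodium alkoxide with benzyl bromide, which is far more reactive than the primary alkyl chloride that must survive.

Step 3
Reactants: 6 hepta-1,6-diene
Product: 7 1,2:6,7-diepoxyheptane (statistical mixture of stereoisomers)
Conditions: mCPBA (2.4 equiv), NaHCO3, CH2Cl2, 0 °C to rt
Reagents that add atoms: meta-chloroperoxybenzoic acid, OOC(=O)c1cccc(Cl)c1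
Why: Prilezhaev epoxidation of both monosubstituted alkenes; no stereocontrol is sought because step 4 selects the wanted isomer.

Step 4
Reactants: 7 1,2:6,7-diepoxyheptane (stereoisomer mixture)
Product: 8 (2R,6R)-1,2:6,7-diepoxyheptane
Conditions: (R,R)-(salen)Co(OAc) [acetato (R,R)-N,N'-bis(3,5-di-tert-butylsalicylidene)cyclohexane-1,2-diaminato cobalt, trivalent cobalt] (1 mol %), H2O (1.1 equiv), THF (minimal), 0 °C to rt; distillation
Reagents that add atoms: none
Why: Jacobsen hydrolytic kinetic resolution: the chiral cobalt salen complex hydrolyses every (S)-configured oxirane, so only the C2-symmetric (2R,6R) isomer (at most a quarter of the mixture) stays as diepoxide and is distilled from the polar diol and tetrol, which sets by catalyst control the two centres that become C4' and C6.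

Step 5
Reactants: 5 ({[(2S)-11-chloroundecan-2-yl]oxy}methyl)benzene; 8 (2R,6R)-1,2:6,7-diepoxyheptane
Product: 10 (4S,15S)-15-(benzyloxy)-1-[(2R)-oxiran-2-yl]hexadecan-4-ol, via alkylmagnesium chloride 9 (not isolated)
Conditions: 5, Mg, BrCH2CH2Br (cat.), THF, reflux; then added slowly to 8 (2.5 equiv), CuI (10 mol %), THF, −40 °C; aq NH4Cl at −40 °C; excess 8 recovered by distillation
Reagents that add atoms: none
Why: Grignard formation and copper-catalysed SN2 opening at the CH2 terminus of one of the two homotopic oxiranes of 8 (used in excess to suppress double addition); the oxirane carbon keeps its geometry and becomes the (S)-carbinol C4'.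

Step 6
Reactants: 10 (4S,15S)-15-(benzyloxy)-1-[(2R)-oxiran-2-yl]hexadecan-4-ol
Product: 11 (2R)-2-[(4S,15S)-4,15-bis(benzyloxy)hexadecyl]oxirane
Conditions: NaH, BnBr, Bu4NI (cat.), THF/DMF, 0 °C to rt
Reagents that add atoms: benzyl bromide, BrCc1ccccc1
Why: Williamson ether synthesis; intermolecular O-benzylation should outrun opening of the distal oxirane, which would need 6-exo attack at its substituted carbon or a 7-endo closure.

Step 7
Reactants: 11 (2R)-2-[(4S,15S)-4,15-bis(benzyloxy)hexadecyl]oxirane; 12 4-methylbenzenesulfonamide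
Product: 13 N-[(2R,6S,17S)-6,17-bis(benzyloxy)-2-hydroxyoctadecyl]-4-methylbenzenesulfonamide
Conditions: 12 (3 equiv), K2CO3 (0.1 equiv), BnEt3NCl (0.1 equiv), 1,4-dioxane, 90 °C
Reagents that add atoms: none
Why: Base-catalysed aminolysis of the terminal epoxide by the sulfonamide anion at the CH2 carbon (SN2), leaving the carbinol stereocentre untouched; excess sulfonamide limits double alkylation.

Step 8
Reactants: 13 N-[(2R,6S,17S)-6,17-bis(benzyloxy)-2-hydroxyoctadecyl]-4-methylbenzenesulfonamide
Product: 14 (2S)-2-[(4S,15S)-4,15-bis(benzyloxy)hexadecyl]-1-(4-methylbenzenesulfonyl)aziridine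
Conditions: PPh3, DIAD, THF, 0 °C to rt
Reagents that add atoms: none
Why: Intramolecular Mitsunobu reaction: the sulfonamide nitrogen displaces the activated secondary hydroxyl in a 3-exo-tet SN2 closure with inversion, turning the (R)-carbinol into the (S)-aziridine carbon that is C6 of the target.

Step 9
Reactants: 14 (2S)-2-[(4S,15S)-4,15-bis(benzyloxy)hexadecyl]-1-(4-methylbenzenesulfonyl)aziridine; 15 2-(2-bromoethyl)-2-methyl-1,3-dioxolane
Product: 19 (2S)-2-[(4S,15S)-4,15-bis(benzyloxy)hexadecyl]-6-methyl-1-(4-methylbenzenesulfonyl)-1,2,3,4-tetrahydropyridine, via Grignard reagent 16 (not isolated), via sulfonamido ketal 17 (not isolated), via sulfonamido ketone 18 (not isolated)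
Conditions: 15 (3 equiv), Mg, THF, below 30 °C; then 14, CuBr·SMe2 (15 mol %), THF, −40 to 0 °C; then 2 M HCl (aq), 40 °C; aqueous layer removed, TsOH·H2O (10 mol %), toluene, reflux (Dean–Stark), same vessel
Reagents that add atoms: none
Why: The soft organocopper species formed from Grignard 16 attacks the unsubstituted aziridine carbon C5 in an SN2 ring opening (C4–C5 bond), and the resulting magnesium sulfonamide 17 is unmasked by acid to ketone 18, whose sulfonamide nitrogen adds to the C2 carbonyl and loses water to the endocyclic ene-sulfonamide (N1–C2 bond). The closest known reactions are the copper-catalysed Grignard opening of N-sulfonylaziridines and the acid-catalysed cyclodehydration of δ-sulfonamido ketones; together they amount to a formal [3+3] annulation. The six-membered ring closes by 6-exo-trig attack of nitrogen on the carbonyl (or oxocarbenium) carbon followed by E1-type dehydration. No new stereocentre is formed: C6 is retained because only the C5–N bond of the aziridine is broken, and C2 and C3 stay trigonal for step 10. The step needs attack at CH2 and not at the substituted aziridine carbon, which the steric bias of a 2-alkyl aziridine towards a copper-bound primary alkyl secures, and an endocyclic instead of an exocyclic alkene, which the trisubstituted, nitrogen-conjugated position secures thermodynamically.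

Step 10
Reactants: 19 (2S)-2-[(4S,15S)-4,15-bis(benzyloxy)hexadecyl]-6-methyl-1-(4-methylbenzenesulfonyl)-1,2,3,4-tetrahydropyridine
Product: 21 (2R,3S,6S)-6-[(4S,15S)-4,15-bis(benzyloxy)hexadecyl]-2-methyl-1-(4-methylbenzenesulfonyl)piperidin-3-ol, via alkylborane 20 (not isolated)
Conditions: BH3·THF (3 equiv), THF, 0 °C to rt; then NaOH (aq), H2O2, 0 °C to rt
Reagents that add atoms: hydrogen peroxide, OO
Why: Hydroboration–oxidation: borane adds syn with boron at C3 (the nucleophilic β-carbon of the ene-sulfonamide) and hydrogen at C2 from the face anti to the C6 chain, which is held pseudoaxial by allylic strain with the N-sulfonyl group, and oxidation with retention should give the C2 methyl cis to the C6 chain and the C3 hydroxyl trans to both (2R,3S).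

Step 11
Reactants: 21 (2R,3S,6S)-6-[(4S,15S)-4,15-bis(benzyloxy)hexadecyl]-2-methyl-1-(4-methylbenzenesulfonyl)piperidin-3-ol
Product: 22 (2R,3S,6S)-6-[(4S,15S)-4,15-dihydroxyhexadecyl]-2-methylpiperidin-3-ol
Conditions: Na, NH3 (l), THF, −78 to −33 °C; then NH4Cl
Reagents that add atoms: none
Why: Dissolving-metal reduction (Birch-type) cleaves the N–S bond of the sulfonamide and both benzylic C–O bonds in one operation without touching the stereocentres.

Compound list
1 | 1-bromo-8-chlorooctane | ClCCCCCCCCBr | starting material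
2 | (S)-propylene oxide, (2S)-2-methyloxirane | C[C@H]1CO1 | starting material
3 | 8-chlorooctylmagnesium bromide | ClCCCCCCCC[Mg]Br | intermediate
4 | (2S)-11-chloroundecan-2-ol | C[C@H](O)CCCCCCCCCCl | intermediate
5 | ({[(2S)-11-chloroundecan-2-yl]oxy}methyl)benzene | C[C@H](OCc1ccccc1)CCCCCCCCCCl | intermediate
6 | hepta-1,6-diene | C=CCCCC=C | starting material
7 | 1,2:6,7-diepoxyheptane, mixture of stereoisomers | C1OC1CCCC1CO1 | intermediate
8 | (2R,6R)-1,2:6,7-diepoxyheptane | C1O[C@@H]1CCC[C@@H]1CO1 | intermediate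
9 | [(10S)-10-(benzyloxy)undecyl]magnesium chloride | C[C@H](OCc1ccccc1)CCCCCCCCC[Mg]Cl | intermediate
10 | (4S,15S)-15-(benzyloxy)-1-[(2R)-oxiran-2-yl]hexadecan-4-ol | C[C@H](OCc1ccccc1)CCCCCCCCCC[C@H](O)CCC[C@@H]1CO1 | intermediate
11 | (2R)-2-[(4S,15S)-4,15-bis(benzyloxy)hexadecyl]oxirane | C[C@H](OCc1ccccc1)CCCCCCCCCC[C@H](OCc1ccccc1)CCC[C@@H]1CO1 | intermediate
12 | 4-methylbenzenesulfonamide | Cc1ccc(cc1)S(N)(=O)=O | starting material
13 | N-[(2R,6S,17S)-6,17-bis(benzyloxy)-2-hydroxyoctadecyl]-4-methylbenzenesulfonamide | C[C@H](OCc1ccccc1)CCCCCCCCCC[C@H](OCc1ccccc1)CCC[C@@H](O)CNS(=O)(=O)c1ccc(C)cc1 | intermediate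
14 | (2S)-2-[(4S,15S)-4,15-bis(benzyloxy)hexadecyl]-1-(4-methylbenzenesulfonyl)aziridine | C[C@H](OCc1ccccc1)CCCCCCCCCC[C@H](OCc1ccccc1)CCC[C@H]1CN1S(=O)(=O)c1ccc(C)cc1 | intermediate
15 | 2-(2-bromoethyl)-2-methyl-1,3-dioxolane | CC1(CCBr)OCCO1 | starting material
16 | [2-(2-methyl-1,3-dioxolan-2-yl)ethyl]magnesium bromide | CC1(CC[Mg]Br)OCCO1 | intermediate
17 | N-[(4S,8S,19S)-8,19-bis(benzyloxy)-1-(2-methyl-1,3-dioxolan-2-yl)icosan-4-yl]-4-methylbenzenesulfonamide | C[C@H](OCc1ccccc1)CCCCCCCCCC[C@H](OCc1ccccc1)CCC[C@@H](CCCC1(C)OCCO1)NS(=O)(=O)c1ccc(C)cc1 | intermediate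
18 | N-[(6S,10S,21S)-10,21-bis(benzyloxy)-2-oxodocosan-6-yl]-4-methylbenzenesulfonamide | C[C@H](OCc1ccccc1)CCCCCCCCCC[C@H](OCc1ccccc1)CCC[C@@H](CCCC(C)=O)NS(=O)(=O)c1ccc(C)cc1 | intermediate
19 | (2S)-2-[(4S,15S)-4,15-bis(benzyloxy)hexadecyl]-6-methyl-1-(4-methylbenzenesulfonyl)-1,2,3,4-tetrahydropyridine | C[C@H](OCc1ccccc1)CCCCCCCCCC[C@H](OCc1ccccc1)CCC[C@H]1CCC=C(C)N1S(=O)(=O)c1ccc(C)cc1 | intermediate
20 | C3-borane of 21 (BH2 in place of the C3 hydroxyl, same spatial arrangement: boron trans to the C2 methyl and to the C6 chain) | C[C@H](OCc1ccccc1)CCCCCCCCCC[C@H](OCc1ccccc1)CCC[C@H]1CC[C@H](B)[C@@H](C)N1S(=O)(=O)c1ccc(C)cc1 | intermediate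
21 | (2R,3S,6S)-6-[(4S,15S)-4,15-bis(benzyloxy)hexadecyl]-2-methyl-1-(4-methylbenzenesulfonyl)piperidin-3-ol | C[C@H](OCc1ccccc1)CCCCCCCCCC[C@H](OCc1ccccc1)CCC[C@H]1CC[C@H](O)[C@@H](C)N1S(=O)(=O)c1ccc(C)cc1 | intermediate
22 | (2R,3S,6S)-6-[(4S,15S)-4,15-dihydroxyhexadecyl]-2-methylpiperidin-3-ol | C[C@H](O)CCCCCCCCCC[C@H](O)CCC[C@H]1CC[C@H](O)[C@@H](C)N1 | target

Total step count: 11. Longest linear sequence: 9 steps (1 → 4 → 5 → 10 → 11 → 13 → 14 → 19 → 21 → 22; the branch 6 → 7 → 8 → 10 is equally long).

Steps most likely to fail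

Step 10. Borane may attack both faces of the ene-sulfonamide, or the β-sulfonamido borane may lose boron by β-elimination before oxidation. The fallback sets out from 19 and returns at 21. The far bulkier OsO4 (cat.) with NMO in acetone/water should osmylate the alkene anti to the pseudoaxial C6 chain and give the 2,3-diol hemiaminal F1, with the C3 hydroxyl already in its final configuration. Treatment of F1 with Me4NBH(OAc)3 in AcOH/MeCN at −20 °C should ionise the hemiaminal to the N-sulfonyliminium ion. The boron bound to the C3 oxygen should then deliver hydride to C2 on the face of that oxygen (hydroxyl-directed reduction of the Evans–Saksena type). Hydrogen at C2 thus ends cis to the C3 hydroxyl and the methyl trans to it, which is 21.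

Step 5. The alkyl chloride may resist magnesium insertion, the Grignard may open both oxiranes of 8, or the intermediate alkoxide may close onto the remaining oxirane. The fallback sets out from 5 (through the same Grignard 9) and returns at 11, with no bis-electrophile exposed to the organometallic. Grignard 9 and (S)-2-(chloromethyl)oxirane (CuI cat., THF, −40 °C) should give the chlorohydrin F2. NaOH closes it to the (S)-oxirane F3. But-3-enylmagnesium bromide with CuI opens F3 at CH2 to the alkenol F4, which carries the C4' carbinol. NaH and BnBr give the bis-benzyl ether F5. mCPBA gives the terminal epoxide F6 in both configurations at the new oxirane carbon. Hydrolytic kinetic resolution of F6 with the same (R,R)-(salen)Co(OAc) catalyst and H2O (0.55 equiv) should leave the (R)-oxirane, which is 11.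

Step 9. The ketal Grignard may decompose thermally, some attack may occur at the substituted aziridine carbon, or the acid stage may stall at the open ketone or re-form the ketal. The fallback sets out from 14 and returns at 19, with an alkene as the ketone surrogate. But-3-enylmagnesium bromide with CuI (THF, −40 to 0 °C) opens 14 at CH2 to the sulfonamido alkene F7. Tsuji–Wacker oxidation (PdCl2 10 mol %, CuCl, O2, DMF/H2O) converts the terminal alkene into the methyl ketone 18, now isolated. TsOH (cat.) in refluxing toluene with a Dean–Stark trap, in the absence of any diol, then dehydrates 18 to 19.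

Further compounds
F1 | step 10 | N-tosyl (3S,6S)-6-[(4S,15S)-4,15-bis(benzyloxy)hexadecyl]-2-methylpiperidine-2,3-diol, hemiaminal carbon C2 not defined | C[C@H](OCc1ccccc1)CCCCCCCCCC[C@H](OCc1ccccc1)CCC[C@H]1CC[C@H](O)C(C)(O)N1S(=O)(=O)c1ccc(C)cc1
F2 | step 5 | (2S,13S)-13-(benzyloxy)-1-chlorotetradecan-2-ol | C[C@H](OCc1ccccc1)CCCCCCCCCC[C@H](O)CCl
F3 | step 5 | (2S)-2-[(11S)-11-(benzyloxy)dodecyl]oxirane | C[C@H](OCc1ccccc1)CCCCCCCCCC[C@H]1CO1
F4 | step 5 | (6S,17S)-17-(benzyloxy)octadec-1-en-6-ol | C[C@H](OCc1ccccc1)CCCCCCCCCC[C@H](O)CCCC=C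
F5 | step 5 | (6S,17S)-6,17-bis(benzyloxy)octadec-1-ene | C[C@H](OCc1ccccc1)CCCCCCCCCC[C@H](OCc1ccccc1)CCCC=C
F6 | step 5 | 2-[(4S,15S)-4,15-bis(benzyloxy)hexadecyl]oxirane, both configurations at the oxirane carbon | C[C@H](OCc1ccccc1)CCCCCCCCCC[C@H](OCc1ccccc1)CCCC1CO1
F7 | step 9 | N-[(5R,9S,20S)-9,20-bis(benzyloxy)henicos-1-en-5-yl]-4-methylbenzenesulfonamide | C[C@H](OCc1ccccc1)CCCCCCCCCC[C@H](OCc1ccccc1)CCC[C@@H](CCCC=C)NS(=O)(=O)c1ccc(C)cc1
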